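## Analysis of the target

The target is a 2,3-dihydrobenzofuran (O1, C2, C3, benzo ring A from C3a to C7a). C2 carries the 4-hydroxyphenyl ring B, C3 the 3,5-dihydroxyphenyl ring C, and C5 an (E)-3,5-dihydroxystyryl arm. The only stereocentres are C2 and C3, both S and contiguous, with rings B and C trans across the five-membered ring. Trans is the less strained arrangement, so the relative configuration is the easy part and the absolute configuration the hard part. The C2–O1 bond is a benzylic aryl ether para to a phenol oxygen: acid can ionise it and hot base can open it through a quinone methide. The stilbene is electron-rich, photoisomerisable and easily hydrogenated, and the five phenols oxidise in air under base. The difficulty is that C2 and C3 carry only aryl groups and hydrogen, so there is no handle for auxiliary or chelate control, and ring A must end up 1,2,4-trisubstituted in one defined way. The strategy rests on two features. O1 and C3 sit on the adjacent ring A carbons C7a and C3a, which is the pattern an aryne leaves after taking up an oxygen nucleophile and a carbon electrophile. The O1–C2–C3 triad is the O–C–C unit of a trans-stilbene oxide, whose configuration at C2 can be set by a reliable catalytic epoxidation and then left untouched.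

## Retrosynthetic reasoning

**20 to 19.** The last cut is at the four O–methyl bonds of rings C and of the styryl ring. Methyl ethers are the only groups that survive fluoride, hydroxide and both palladium steps without comment. Ring B is already a free phenol at this point; under a boron Lewis acid it becomes an aryloxyborane, a weak π-donor, so the pull on C2–O1 is smaller than with a ring B methyl ether. The forward step must cleave four aryl methyl ethers without ionising C2–O1 or adding acid to the stilbene.

**19 to 18.** C4–H is traced back to C4–Cl. The chlorine has no place in the target; it is there to steer the aryne step. It is removed after the arm is attached because a bromide would be reduced before a chloride. The forward step must reduce a doubly ortho-substituted aryl chloride and spare the stilbene.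

**18 to 16 and 17.** The C5–vinyl bond is cut, leading to the aryl bromide 16 and the commercial styrene 17. Attaching the arm after the ring is built keeps an alkene and a second nucleophilic dimethoxyphenyl ring away from the aryne. The forward Heck step must give the (E)-alkene and react at C5–Br only.

**16 to 15.** The ring B phenol is traced back to its triflate. The triflate is not a mere protecting group: it makes ring B electron-poor, which decides which C–O bond of the oxirane breaks in the key step. It must come off before the palladium steps because it would compete with the bromide.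

**15 to 3 and 11 (through aryne 12).** This is the central cut, through C7a–O1 and C3a–C3. Cutting here forms both bonds to ring A in one operation and keeps O1–C2 intact, so the configuration at C2 can be bought beforehand in oxide 3. Cutting O1–C2 or C2–C3 instead would force the ring-forming step itself to create C2 enantioselectively. The forward step must control three things: which aryne carbon takes oxygen, which oxirane C–O bond breaks, and the trans ring closure.

**3 to 2 to 1.** The two oxirane C–O bonds are traced back to the (E)-alkene of 2, which comes from commercial phenol 1 by O-sulfonylation. A chiral ketone-catalysed (Shi-type) epoxidation of an (E)-stilbene is among the most dependable ways to set such a centre, and syn oxygen transfer fixes the trans oxide.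

**11 to 9 to 5 to 4.** The silyl triflate 11 goes back to commercial phenol 4. The C6–Si bond comes from a carbamate-directed metalation at the only position ortho to oxygen, and the carbamate is then exchanged for the triflate. The bromine at C3 rules out an alkyllithium, so a lithium amide with in situ silylation is required.

## Alternatives that were turned down

**Alternative 1: conjunctive cross-coupling on boron.**
- Disconnection: C2–ring B and C3–C3a are cut on an open chain; O1–C7a is closed later.
- Forward key step: an ate complex from a β-aryl alkenyl boronic ester and an aryllithium meets the arylpalladium formed from a ring A triflate under a palladium catalyst with a chiral ferrocenyl diphosphine. Ring B migrates from boron to C2 anti to palladium, and reductive elimination forms C3–C3a. The product is methyl 3-[(1S,2S)-1-(3,5-dimethoxyphenyl)-2-(4-methoxyphenyl)-2-(4,4,5,5-tetramethyl-1,3,2-dioxaborolan-2-yl)ethyl]-4-fluorobenzoate A1.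
- For: both stereocentres are set in one catalytic enantioselective step from achiral pieces. The anti 1,2-shift turns alkene geometry into relative configuration stereospecifically, with no cation involved. No directing chlorine is needed. On precedent for the reaction class and on catalyst control of both centres it is stronger than the chosen route.
- Against: β-aryl alkenyl boron ate complexes are the slow substrates of this coupling, and direct Suzuki-type transfer competes. A1 is still an open chain: it needs oxidation of C–B, ring closure by fluoride displacement, and conversion of the ester into the styryl arm through reduction, oxidation and olefination. Ring B ends as a methyl ether para to C2, the worst case for the final demethylation.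
- Comparison: the chosen route closes the ring and forms both ring A bonds in one step, needs four steps after it instead of about seven, and never has a ring B methyl ether. It pays with an unprecedented key step.

**Alternative 2: ruthenium (2+2+2) construction of ring A.**
- Disconnection: three bonds of ring A (C3a–C7a, C4–C5, C6–C7) are cut.
- Forward key step: a cyclopentadienyl ruthenium chloride catalyst cyclotrimerises a 1,6-diyne with an (E)-enyne. The diyne is a silyl-capped ynol ether that already holds C2 and C3. Ring A and the dihydrofuran ring close together, giving trimethyl{(2S,3S)-3-(3,5-dimethoxyphenyl)-5-[(E)-2-(3,5-dimethoxyphenyl)ethenyl]-2-(4-methoxyphenyl)-2,3-dihydro-1-benzofuran-7-yl}silane A2.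
- For: the whole carbon skeleton, arm included, arrives in one step, so no late Heck coupling or dehalogenation is needed; here it is stronger than the chosen route. The stereodiad is made on an open chain, where standard asymmetric methods apply.
- Against: the ynol ether of a secondary benzylic alcohol is fragile (ketene formation, sigmatropic shifts). The enyne can insert in two orientations and its alkene can take part. The diyne with two stereocentres would need roughly eight to ten steps. A protodesilylation and a five-fold demethylation including ring B follow.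
- Comparison: the chosen route reaches its two key precursors in two and three steps from commercial phenols, and its risk sits in one step, not spread over a long and sensitive precursor synthesis.

**Alternative 3: ortho-quinone methide plus chiral sulfur ylide, (4+1) annulation.**
- Disconnection: C2–C3 and O1–C2 are cut, C2 being a one-carbon unit.
- Forward key step: a carbonate base unmasks an ortho-quinone methide from a 2-(α-sulfonylbenzyl)phenol and an ylide from a chiral S-benzyl thiolanium salt. The ylide carbon adds to the methide carbon (C2–C3), and the phenoxide displaces the sulfide (O1–C2) to give (2S,3S)-5-bromo-3-(3,5-dimethoxyphenyl)-2-(4-methoxyphenyl)-2,3-dihydro-1-benzofuran A3.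
- For: the ring construction is close to known annulations and inherently trans-selective (anti betaine, then backside displacement). A3 has no chlorine to remove. On reliability of ring formation and on the endgame before demethylation it is stronger than the chosen route.
- Against: the chiral sulfide is stoichiometric. Semi-stabilised benzyl ylides add to a planar quinone methide with less predictable enantioselectivity, and reversible betaine formation can erode it. Both centres depend on this one reagent-controlled addition. Ring B is again a methyl ether para to C2.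
- Comparison: the chosen route takes its enantiopurity from a catalytic epoxidation of an (E)-stilbene and carries it through a bond that is never broken. It keeps ring B as a triflate or free phenol throughout. It accepts one extra step to remove chlorine.

Key step: step 6

Assumption (remark on the chemistry): the D-fructose-derived Shi ketone is taken to attack (E)-stilbene 2 on the same face as (E)-stilbene itself, giving the (2R,3R)-oxide 3. With C2–O1 retained and C3 re-formed trans, this oxide maps onto the (2S,3S) ring; both descriptors change from R to S only because the CIP ranks change when the oxirane oxygen at C3 is replaced by C3a.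

## Route

Step 1
Reactants: 1 pterostilbene, 4-[(E)-2-(3,5-dimethoxyphenyl)ethenyl]phenol
Product: 2 4-[(E)-2-(3,5-dimethoxyphenyl)ethenyl]phenyl trifluoromethanesulfonate
Conditions: PhNTf2, Et3N, DMAP (cat.), CH2Cl2, 0 °C to rt
Reagents that add atoms: N-phenylbis(trifluoromethanesulfonimide), O=S(=O)(N(c1ccccc1)S(=O)(=O)C(F)(F)F)C(F)(F)F
Why: O-sulfonylation of the phenol with a mild triflyl donor that leaves the alkene and the electron-rich ring C alone. The triflate makes ring B electron-poor, which later decides which C–O bond of the oxirane breaks.

Step 2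
Reactants: 2 4-[(E)-2-(3,5-dimethoxyphenyl)ethenyl]phenyl trifluoromethanesulfonate
Product: 3 4-[(2R,3R)-3-(3,5-dimethoxyphenyl)oxiran-2-yl]phenyl trifluoromethanesulfonate
Conditions: D-fructose-derived Shi ketone (1,2:4,5-di-O-isopropylidene-β-D-erythro-2,3-hexodiulo-2,6-pyranose, 30 mol %), KHSO5 (as 2KHSO5·KHSO4·K2SO4), K2CO3, Bu4NHSO4 (cat.), MeCN/CH2(OMe)2/aq. Na2B4O7 buffer, 0 °C
Reagents that add atoms: potassium peroxymonosulfate, [K+].[O-]S(=O)(=O)OO
Why: Shi asymmetric epoxidation: the chiral dioxirane formed from the ketone and KHSO5 transfers oxygen syn through a spiro transition state, so the (E)-alkene gives the trans oxide, and with the D-fructose-derived ketone (E)-stilbenes give the (R,R)-oxide. This sets C2 of the target; the second centre is re-formed in step 6. The buffered medium at 0 °C should leave the aryl triflate intact, and the electron-poor ring B makes the oxide resistant to ring opening.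

Step 3
Reactants: 4 3-bromo-2-chlorophenol
Product: 5 3-bromo-2-chlorophenyl N-(propan-2-yl)carbamate
Conditions: i-PrNCO, Et3N (cat.), CH2Cl2, rt
Reagents that add atoms: 2-isocyanatopropane, CC(C)N=C=O
Why: Base-catalysed addition of the phenol to the isocyanate gives an N-monoalkyl carbamate, an ortho-directing group that can later be removed under mild base.

Step 4
Reactants: 5 3-bromo-2-chlorophenyl N-(propan-2-yl)carbamate
Product: 9 3-bromo-2-chloro-6-(trimethylsilyl)phenyl N-(propan-2-yl)carbamate, via N-silyl carbamate 6 (not isolated), via ortho-lithiated N-silyl carbamate 7 (not isolated), via C-silylated N-silyl carbamate 8 (not isolated)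
Conditions: TBSOTf, TMEDA, Et2O, 0 °C to rt; then TMSCl, LiTMP (lithium 2,2,6,6-tetramethylpiperidide), THF, −78 °C; aq. NaHSO4
Reagents that add atoms: chlorotrimethylsilane, C[Si](C)(C)Cl; tert-butyldimethylsilyl trifluoromethanesulfonate, CC(C)(C)[Si](C)(C)OS(=O)(=O)C(F)(F)F (its silyl group stays only in 6, 7 and 8)
Why: Directed ortho-metalation with in situ silylation: N-silylation masks the N–H, the carbamate directs the lithium amide to C6 (the only position ortho to it), and aryllithium 7 is trapped at once by TMSCl; acidic work-up removes the N-silyl group. A lithium amide replaces the usual alkyllithium because the C3 bromide would undergo bromine–lithium exchange, and the in situ quench leaves no time for anionic Fries rearrangement or loss of LiBr.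

Step 5
Reactants: 9 3-bromo-2-chloro-6-(trimethylsilyl)phenyl N-(propan-2-yl)carbamate
Product: 11 3-bromo-2-chloro-6-(trimethylsilyl)phenyl trifluoromethanesulfonate, via 3-bromo-2-chloro-6-(trimethylsilyl)phenol 10 (not isolated)
Conditions: DBU, Et2NH, MeCN, 40 °C; then PhNTf2, rt
Reagents that add atoms: N-phenylbis(trifluoromethanesulfonimide), O=S(=O)(N(c1ccccc1)S(=O)(=O)C(F)(F)F)C(F)(F)F
Why: Base-induced E1cB cleavage of the N–H carbamate (the isocyanate is scavenged by Et2NH) frees phenoxide 10, which is triflated in the same flask. The protodesilylation-prone ortho-silyl phenol is never isolated.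

Step 6
Reactants: 3 4-[(2R,3R)-3-(3,5-dimethoxyphenyl)oxiran-2-yl]phenyl trifluoromethanesulfonate; 11 3-bromo-2-chloro-6-(trimethylsilyl)phenyl trifluoromethanesulfonate
Product: 15 4-[(2S,3S)-5-bromo-4-chloro-3-(3,5-dimethoxyphenyl)-2,3-dihydro-1-benzofuran-2-yl]phenyl trifluoromethanesulfonate, via 4-bromo-3-chlorobenzyne 12 (not isolated), via oxiranium zwitterion 13 (not isolated), via open benzylic zwitterion 14 (not isolated)
Conditions: CsF, MeCN, rt, slow addition of 11
Reagents that add atoms: none
Why: Proposed new method: fluoride removes the silyl group of 11 and triflate leaves to give aryne 12; the oxirane oxygen of 3 adds to the aryne carbon remote from chlorine (the future C7a) to give zwitterion 13 with the carbanion at C3a, the strained oxiranium opens at the carbon bearing ring C to the benzylic cation of 14, and the C3a carbanion captures it, so that C7a–O1 and C3a–C3 are formed and the oxirane is expanded to the dihydrofuran. The closest known reaction type is the fluoride-induced insertion of arynes into the C–O bond of monoaryl epoxides to give dihydrobenzofurans; new here are the regiocontrol demanded on both partners and the transfer of configuration from a 2,3-diaryl oxirane. The five-membered ring closes by intramolecular collapse of the aryl anion and benzylic cation pair, a three-to-five ring expansion at a planar cation, so no stereoelectronic ring-closure constraint applies. C2 is not a new centre: its C–O bond is never broken, so the configuration from step 2 is carried over, R in 3 becoming S in 15 only through a change of CIP ranks. C3 is re-formed from the planar cation under control of C2, with ring C ending anti to ring B in the less strained trans ring. Aryne regioselectivity rests on the chlorine at the future C4, which distorts the aryne and stabilises the adjacent carbanion, reinforced by the bromine at the future C5; chlorine, not bromine, sits next to the carbanion because it is the poorer leaving group for a second elimination. Regioselectivity of C–O cleavage rests on the triflyloxy group, which makes a cation at C2 much less stable than one at C3; cleavage at the wrong carbon would give a constitutional isomer and not the enantiomer, so enantiopurity is not eroded. The main competing path is proton transfer within the zwitterion to an aryl vinyl ether, countered by an aprotic medium at room temperature and slow addition of 11.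

Step 7
Reactants: 15 4-[(2S,3S)-5-bromo-4-chloro-3-(3,5-dimethoxyphenyl)-2,3-dihydro-1-benzofuran-2-yl]phenyl trifluoromethanesulfonate
Product: 16 4-[(2S,3S)-5-bromo-4-chloro-3-(3,5-dimethoxyphenyl)-2,3-dihydro-1-benzofuran-2-yl]phenol
Conditions: Et4NOH (aq.), 1,4-dioxane, rt
Reagents that add atoms: none
Why: Hydroxide attacks sulfur of the aryl triflate (S–O cleavage) and releases the phenoxide at room temperature; aryl bromide, aryl chloride, methyl ethers and both stereocentres are inert. The triflate has to go now because it would compete with the bromide in the palladium step.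

Step 8
Reactants: 16 4-[(2S,3S)-5-bromo-4-chloro-3-(3,5-dimethoxyphenyl)-2,3-dihydro-1-benzofuran-2-yl]phenol; 17 3,5-dimethoxystyrene
Product: 18 4-[(2S,3S)-4-chloro-3-(3,5-dimethoxyphenyl)-5-[(E)-2-(3,5-dimethoxyphenyl)ethenyl]-2,3-dihydro-1-benzofuran-2-yl]phenol
Conditions: Pd(OAc)2 (5 mol %), P(o-tol)3, Et3N, DMF, 100 °C, dark
Reagents that add atoms: none
Why: Heck reaction: zerovalent palladium inserts into C5–Br, far faster than into the hindered C4–Cl bond with a triarylphosphine; syn carbopalladation at the terminal carbon of the styrene and syn β-hydride elimination give the (E)-stilbene. Free phenols are tolerated under amine-base conditions.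

Step 9
Reactants: 18 4-[(2S,3S)-4-chloro-3-(3,5-dimethoxyphenyl)-5-[(E)-2-(3,5-dimethoxyphenyl)ethenyl]-2,3-dihydro-1-benzofuran-2-yl]phenol
Product: 19 4-[(2S,3S)-3-(3,5-dimethoxyphenyl)-5-[(E)-2-(3,5-dimethoxyphenyl)ethenyl]-2,3-dihydro-1-benzofuran-2-yl]phenol
Conditions: Pd(OAc)2 (5 mol %), XPhos (2-dicyclohexylphosphino-2',4',6'-triisopropylbiphenyl), HCO2Na, DMF/H2O, 80 °C
Reagents that add atoms: none
Why: Palladium-catalysed transfer hydrodechlorination: the bulky electron-rich biarylphosphine allows oxidative addition into the hindered C4–Cl bond, formate replaces chloride and decarboxylates to an arylpalladium hydride, and reductive elimination gives C4–H. A ligated homogeneous catalyst with formate as the only hydride source is a poor alkene hydrogenation system, so the stilbene should survive.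

Step 10
Reactants: 19 4-[(2S,3S)-3-(3,5-dimethoxyphenyl)-5-[(E)-2-(3,5-dimethoxyphenyl)ethenyl]-2,3-dihydro-1-benzofuran-2-yl]phenol
Product: 20 (2S,3S)-trans-δ-viniferin, 5-[(2S,3S)-5-[(E)-2-(3,5-dihydroxyphenyl)ethenyl]-2-(4-hydroxyphenyl)-2,3-dihydro-1-benzofuran-3-yl]benzene-1,3-diol
Conditions: BBr3 (excess), CH2Cl2, −78 to 0 °C, dark; then MeOH, aq. NaHCO3
Reagents that add atoms: none
Why: Lewis acid-mediated cleavage of aryl methyl ethers, bromide attacking the methyl group of the boron-complexed ether. The ring B oxygen is an aryloxyborane under these conditions, a weak π-donor, so ionisation of C2–O1 is disfavoured; if it occurred reversibly, reclosure is governed by the intact C3 centre and returns the trans ring.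

## Compound list

1 | pterostilbene, 4-[(E)-2-(3,5-dimethoxyphenyl)ethenyl]phenol | COc1cc(/C=C/c2ccc(O)cc2)cc(OC)c1 | starting material
2 | 4-[(E)-2-(3,5-dimethoxyphenyl)ethenyl]phenyl trifluoromethanesulfonate | COc1cc(/C=C/c2ccc(OS(=O)(=O)C(F)(F)F)cc2)cc(OC)c1 | intermediate
3 | 4-[(2R,3R)-3-(3,5-dimethoxyphenyl)oxiran-2-yl]phenyl trifluoromethanesulfonate | O=S(=O)(Oc1ccc([C@H]2O[C@@H]2c2cc(OC)cc(OC)c2)cc1)C(F)(F)F | intermediate
4 | 3-bromo-2-chlorophenol | Oc1cccc(Br)c1Cl | starting material
5 | 3-bromo-2-chlorophenyl N-(propan-2-yl)carbamate | CC(C)NC(=O)Oc1cccc(Br)c1Cl | intermediate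
6 | 3-bromo-2-chlorophenyl N-[tert-butyl(dimethyl)silyl]-N-(propan-2-yl)carbamate | CC(C)N(C(=O)Oc1cccc(Br)c1Cl)[Si](C)(C)C(C)(C)C | intermediate (not isolated)
7 | 6-lithio derivative of 6, [4-bromo-3-chloro-2-({[tert-butyl(dimethyl)silyl](propan-2-yl)carbamoyl}oxy)phenyl]lithium | [Li]c1ccc(Br)c(Cl)c1OC(=O)N(C(C)C)[Si](C)(C)C(C)(C)C | intermediate (not isolated)
8 | 3-bromo-2-chloro-6-(trimethylsilyl)phenyl N-[tert-butyl(dimethyl)silyl]-N-(propan-2-yl)carbamate | CC(C)N(C(=O)Oc1c([Si](C)(C)C)ccc(Br)c1Cl)[Si](C)(C)C(C)(C)C | intermediate (not isolated)
9 | 3-bromo-2-chloro-6-(trimethylsilyl)phenyl N-(propan-2-yl)carbamate | CC(C)NC(=O)Oc1c([Si](C)(C)C)ccc(Br)c1Cl | intermediate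
10 | 3-bromo-2-chloro-6-(trimethylsilyl)phenol | Oc1c([Si](C)(C)C)ccc(Br)c1Cl | intermediate (not isolated)
11 | 3-bromo-2-chloro-6-(trimethylsilyl)phenyl trifluoromethanesulfonate | C[Si](C)(C)c1ccc(Br)c(Cl)c1OS(=O)(=O)C(F)(F)F | intermediate
12 | 4-bromo-3-chlorobenzyne (4-bromo-3-chloro-1,2-didehydrobenzene) | ClC1=C(Br)C=CC#C1 | intermediate (not isolated)
13 | oxiranium zwitterion: oxide 3 with its oxygen bonded to C1 of a 4-bromo-3-chlorophenyl group that carries the carbanion at C2 | O=S(=O)(Oc1ccc([C@H]2[O+](c3ccc(Br)c(Cl)[c-]3)[C@@H]2c2cc(OC)cc(OC)c2)cc1)C(F)(F)F | intermediate (not isolated)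
14 | open zwitterion: aryl ether at C2 (configuration retained), benzylic cation at the carbon bearing ring C, carbanion ortho to the ether oxygen | O=S(=O)(Oc1ccc([C@@H](Oc2ccc(Br)c(Cl)[c-]2)[CH+]c2cc(OC)cc(OC)c2)cc1)C(F)(F)F | intermediate (not isolated)
15 | 4-[(2S,3S)-5-bromo-4-chloro-3-(3,5-dimethoxyphenyl)-2,3-dihydro-1-benzofuran-2-yl]phenyl trifluoromethanesulfonate | O=S(=O)(Oc1ccc([C@H]2Oc3ccc(Br)c(Cl)c3[C@@H]2c2cc(OC)cc(OC)c2)cc1)C(F)(F)F | intermediate
16 | 4-[(2S,3S)-5-bromo-4-chloro-3-(3,5-dimethoxyphenyl)-2,3-dihydro-1-benzofuran-2-yl]phenol | Oc1ccc([C@H]2Oc3ccc(Br)c(Cl)c3[C@@H]2c2cc(OC)cc(OC)c2)cc1 | intermediate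
17 | 3,5-dimethoxystyrene | C=Cc1cc(OC)cc(OC)c1 | starting material
18 | 4-[(2S,3S)-4-chloro-3-(3,5-dimethoxyphenyl)-5-[(E)-2-(3,5-dimethoxyphenyl)ethenyl]-2,3-dihydro-1-benzofuran-2-yl]phenol | Oc1ccc([C@H]2Oc3ccc(/C=C/c4cc(OC)cc(OC)c4)c(Cl)c3[C@@H]2c2cc(OC)cc(OC)c2)cc1 | intermediate
19 | 4-[(2S,3S)-3-(3,5-dimethoxyphenyl)-5-[(E)-2-(3,5-dimethoxyphenyl)ethenyl]-2,3-dihydro-1-benzofuran-2-yl]phenol | Oc1ccc([C@H]2Oc3ccc(/C=C/c4cc(OC)cc(OC)c4)cc3[C@@H]2c2cc(OC)cc(OC)c2)cc1 | intermediate
20 | (2S,3S)-trans-δ-viniferin | Oc1ccc([C@H]2Oc3ccc(/C=C/c4cc(O)cc(O)c4)cc3[C@@H]2c2cc(O)cc(O)c2)cc1 | target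

## Step count and least certain steps

Total: 10 steps. Longest linear sequence: 8 steps (4 through steps 3, 4, 5, 6, 7, 8, 9 and 10 to 20); the oxide branch (steps 1 and 2) joins at step 6.

**Step 6 (key step).**
- What may go wrong: proton transfer within the zwitterion to an aryl vinyl ether in place of ring closure; leakage of C–O cleavage to the carbon bearing ring B, because the two benzylic cations differ only moderately; poor capture of the aryne by the hindered, weakly nucleophilic oxirane oxygen, so that the aryne is consumed by fluoride or by its own precursor.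
- Fallback (known chemistry, C3–C3a first and O1–C2 second), setting out from 2 and coming back at 19. Epoxidation of 2 with the enantiomeric Shi ketone (from L-sorbose) would give 4-[(2S,3S)-3-(3,5-dimethoxyphenyl)oxiran-2-yl]phenyl trifluoromethanesulfonate F1. Commercial 4-bromo-2-iodophenol is protected (MOMCl, i-Pr2NEt) as 4-bromo-2-iodo-1-(methoxymethoxy)benzene F2, and iodine–magnesium exchange (i-PrMgCl·LiCl, THF, −20 °C, iodine reacting far faster than bromine) gives [5-bromo-2-(methoxymethoxy)phenyl]magnesium chloride F3. CuI-catalysed opening of F1 by F3, with inversion at the carbon bearing ring C, should give 4-[(1R,2S)-2-[5-bromo-2-(methoxymethoxy)phenyl]-2-(3,5-dimethoxyphenyl)-1-hydroxyethyl]phenyl trifluoromethanesulfonate F4. The regiochemistry of this opening is the weak point of the fallback; it is expected for the same electronic reason as in step 6. HCl in MeOH removes the acetal to give 4-[(1R,2S)-2-(5-bromo-2-hydroxyphenyl)-2-(3,5-dimethoxyphenyl)-1-hydroxyethyl]phenyl trifluoromethanesulfonate F5. Mitsunobu cyclisation (PPh3, DIAD, THF) closes O1–C2 with inversion and gives 4-[(2S,3S)-5-bromo-3-(3,5-dimethoxyphenyl)-2,3-dihydro-1-benzofuran-2-yl]phenyl trifluoromethanesulfonate F6. Two inversions on the (2S,3S)-oxide lead to the same ring as two retentions on 3. Et4NOH frees 4-[(2S,3S)-5-bromo-3-(3,5-dimethoxyphenyl)-2,3-dihydro-1-benzofuran-2-yl]phenol F7, and the Heck coupling of step 8 with 17 gives 19 directly, since there is no chlorine to remove.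

**Step 9.**
- What may go wrong: transfer hydrogenation of the stilbene by palladium hydride, above all if the catalyst decays to colloidal metal; slow oxidative addition at the chloride flanked by C3a and the styryl group.
- Fallback, setting out from 16 and coming back at 19: the chlorine is removed before any alkene exists. Palladium-catalysed formylation of the bromide (Pd(OAc)2, di(1-adamantyl)-n-butylphosphine, CO/H2, TMEDA, toluene, 100 °C) would give (2S,3S)-4-chloro-3-(3,5-dimethoxyphenyl)-2-(4-hydroxyphenyl)-2,3-dihydro-1-benzofuran-5-carbaldehyde F8. Its chloride, now ortho to a formyl group, is reduced under the conditions of step 9 to (2S,3S)-3-(3,5-dimethoxyphenyl)-2-(4-hydroxyphenyl)-2,3-dihydro-1-benzofuran-5-carbaldehyde F9. Horner–Wadsworth–Emmons olefination with diethyl (3,5-dimethoxybenzyl)phosphonate (NaH in excess, THF) gives 19.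

**Step 10.**
- What may go wrong: Lewis acid ionisation of C2–O1 followed by irreversible capture of the cation (bromide, or Friedel–Crafts attack by a resorcinol ring), and addition of HBr to the stilbene during quench.
- Fallback, setting out from 19 and coming back at 20: ring B is made electron-poor again before demethylation. PhNTf2 and Et3N give 4-[(2S,3S)-3-(3,5-dimethoxyphenyl)-5-[(E)-2-(3,5-dimethoxyphenyl)ethenyl]-2,3-dihydro-1-benzofuran-2-yl]phenyl trifluoromethanesulfonate F10. BBr3 then gives 4-[(2S,3S)-3-(3,5-dihydroxyphenyl)-5-[(E)-2-(3,5-dihydroxyphenyl)ethenyl]-2,3-dihydro-1-benzofuran-2-yl]phenyl trifluoromethanesulfonate F11, with C2–O1 protected by the same effect that protects it in step 6. Degassed Et4NOH in dioxane at room temperature gives 20.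

**Step 4.**
- What may go wrong: loss of the N-silyl group, so that the N–H carbamate consumes base and fragments to phenoxide and isocyanate; competing deprotonation at C4 next to bromine followed by loss of LiBr.
- Fallback, setting out from 4 and coming back at 11: a fully substituted carbamate that cannot fragment, removed reductively. ClCONEt2 and K2CO3 in MeCN give 3-bromo-2-chlorophenyl N,N-diethylcarbamate F12. LiTMP with TMSCl in situ (THF, −78 °C) gives 3-bromo-2-chloro-6-(trimethylsilyl)phenyl N,N-diethylcarbamate F13. Cp2Zr(H)Cl in THF cleaves the carbamate to phenol 10, isolated this time, which PhNTf2 and Et3N convert into 11. This answers the first failure mode only; the second would show as a separable 4-silyl isomer.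

**Step 8.**
- What may go wrong: slow oxidative addition at the bromide flanked by chlorine, catalyst decay at the temperature then needed, and some arylation at the internal alkene carbon.
- Fallback, setting out from 16 and coming back at 18: Suzuki–Miyaura coupling of 16 with commercial (E)-2-(3,5-dimethoxyphenyl)ethenylboronic acid pinacol ester (PdCl2(dppf), K2CO3, dioxane/H2O, 80 °C), which fixes the alkene position and geometry in the reagent. This fallback makes no new compound (F0).

## Further compounds

F1 | step 6 | 4-[(2S,3S)-3-(3,5-dimethoxyphenyl)oxiran-2-yl]phenyl trifluoromethanesulfonate | O=S(=O)(Oc1ccc([C@@H]2O[C@H]2c2cc(OC)cc(OC)c2)cc1)C(F)(F)F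
F2 | step 6 | 4-bromo-2-iodo-1-(methoxymethoxy)benzene | COCOc1ccc(Br)cc1I
F3 | step 6 | [5-bromo-2-(methoxymethoxy)phenyl]magnesium chloride | COCOc1ccc(Br)cc1[Mg]Cl
F4 | step 6 | 4-[(1R,2S)-2-[5-bromo-2-(methoxymethoxy)phenyl]-2-(3,5-dimethoxyphenyl)-1-hydroxyethyl]phenyl trifluoromethanesulfonate | O=S(=O)(Oc1ccc([C@H](O)[C@H](c2cc(Br)ccc2OCOC)c2cc(OC)cc(OC)c2)cc1)C(F)(F)F
F5 | step 6 | 4-[(1R,2S)-2-(5-bromo-2-hydroxyphenyl)-2-(3,5-dimethoxyphenyl)-1-hydroxyethyl]phenyl trifluoromethanesulfonate | O=S(=O)(Oc1ccc([C@H](O)[C@H](c2cc(Br)ccc2O)c2cc(OC)cc(OC)c2)cc1)C(F)(F)F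
F6 | step 6 | 4-[(2S,3S)-5-bromo-3-(3,5-dimethoxyphenyl)-2,3-dihydro-1-benzofuran-2-yl]phenyl trifluoromethanesulfonate | O=S(=O)(Oc1ccc([C@H]2Oc3ccc(Br)cc3[C@@H]2c2cc(OC)cc(OC)c2)cc1)C(F)(F)F
F7 | step 6 | 4-[(2S,3S)-5-bromo-3-(3,5-dimethoxyphenyl)-2,3-dihydro-1-benzofuran-2-yl]phenol | Oc1ccc([C@H]2Oc3ccc(Br)cc3[C@@H]2c2cc(OC)cc(OC)c2)cc1
F8 | step 9 | (2S,3S)-4-chloro-3-(3,5-dimethoxyphenyl)-2-(4-hydroxyphenyl)-2,3-dihydro-1-benzofuran-5-carbaldehyde | Oc1ccc([C@H]2Oc3ccc(C=O)c(Cl)c3[C@@H]2c2cc(OC)cc(OC)c2)cc1
F9 | step 9 | (2S,3S)-3-(3,5-dimethoxyphenyl)-2-(4-hydroxyphenyl)-2,3-dihydro-1-benzofuran-5-carbaldehyde | Oc1ccc([C@H]2Oc3ccc(C=O)cc3[C@@H]2c2cc(OC)cc(OC)c2)cc1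
F10 | step 10 | 4-[(2S,3S)-3-(3,5-dimethoxyphenyl)-5-[(E)-2-(3,5-dimethoxyphenyl)ethenyl]-2,3-dihydro-1-benzofuran-2-yl]phenyl trifluoromethanesulfonate | O=S(=O)(Oc1ccc([C@H]2Oc3ccc(/C=C/c4cc(OC)cc(OC)c4)cc3[C@@H]2c2cc(OC)cc(OC)c2)cc1)C(F)(F)F
F11 | step 10 | 4-[(2S,3S)-3-(3,5-dihydroxyphenyl)-5-[(E)-2-(3,5-dihydroxyphenyl)ethenyl]-2,3-dihydro-1-benzofuran-2-yl]phenyl trifluoromethanesulfonate | O=S(=O)(Oc1ccc([C@H]2Oc3ccc(/C=C/c4cc(O)cc(O)c4)cc3[C@@H]2c2cc(O)cc(O)c2)cc1)C(F)(F)F
F12 | step 4 | 3-bromo-2-chlorophenyl N,N-diethylcarbamate | CCN(CC)C(=O)Oc1cccc(Br)c1Cl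
F13 | step 4 | 3-bromo-2-chloro-6-(trimethylsilyl)phenyl N,N-diethylcarbamate | CCN(CC)C(=O)Oc1c([Si](C)(C)C)ccc(Br)c1Cl
F0 | step 8 | none | none
A1 | alternative 1 | methyl 3-[(1S,2S)-1-(3,5-dimethoxyphenyl)-2-(4-methoxyphenyl)-2-(4,4,5,5-tetramethyl-1,3,2-dioxaborolan-2-yl)ethyl]-4-fluorobenzoate | COc1ccc([C@@H](B2OC(C)(C)C(C)(C)O2)[C@@H](c2cc(OC)cc(OC)c2)c2cc(C(=O)OC)ccc2F)cc1
A2 | alternative 2 | trimethyl{(2S,3S)-3-(3,5-dimethoxyphenyl)-5-[(E)-2-(3,5-dimethoxyphenyl)ethenyl]-2-(4-methoxyphenyl)-2,3-dihydro-1-benzofuran-7-yl}silane | COc1ccc([C@H]2Oc3c([Si](C)(C)C)cc(/C=C/c4cc(OC)cc(OC)c4)cc3[C@@H]2c2cc(OC)cc(OC)c2)cc1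
A3 | alternative 3 | (2S,3S)-5-bromo-3-(3,5-dimethoxyphenyl)-2-(4-methoxyphenyl)-2,3-dihydro-1-benzofuran | COc1ccc([C@H]2Oc3ccc(Br)cc3[C@@H]2c2cc(OC)cc(OC)c2)cc1
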